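**Retrosynthetic overview**
- The target is cut at its two ring C–O esters. The C6–O bond comes from allylic C–H oxidation (SeO2) of the exocyclic methylene followed by acylation. The C1–O bond comes from a stereoinvertive trivalent-iodine α-acyloxylation of a regiodefined enol silane that delivers the (2R)-2-methylbutanoate directly (key step, new).
- The C3 side chain comes from a syn aldol of the C2–C3 titanium enolate with acetaldehyde, then acetylation.
- The five-membered ring is formed second, by ring-closing metathesis of a 2-siloxy-1,6-diene, which leaves the C2–C3 enol silane; the exocyclic methylene comes from a Wittig reaction.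
- The six-membered ring is formed first: (R)-cryptone from isovaleraldehyde and methyl vinyl ketone (organocatalytic Michael/aldol), then trans,trans conjugate vinylation and enolate alkylation.

Assumption: (2R)-2-methylbutanoic acid and (2E)-3-methylpent-2-enoic acid are bought as single isomers; all bicyclic compounds carry the octahydroindene locants of the target (C1 = carbon of the 2-methylbutanoate, C2 = ring carbonyl, C3 = side-chain carbon, C4 = isopropyl carbon, C6 = carbinol carbon, C7 = methylidene carbon); "top face" is the face of H-3a and "bottom face" that of H-7a.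

**Route**

Step 1
Reactants: 1 3-methylbutanal; 2 but-3-en-2-one
Product: 4 (4R)-4-(propan-2-yl)cyclohex-2-en-1-one [(R)-cryptone], via keto aldehyde 3 (not isolated)
Conditions: (R)-2-[methoxy(diphenyl)methyl]pyrrolidine (5 mol %), ethyl 3,4-dihydroxybenzoate (20 mol %), neat, 4 °C; then LiOH, iPrOH, 23 °C
Reagents that add atoms: none
Why: Enamine-catalysed asymmetric Michael addition (the diarylmethyl ether group shields one enamine face, which fixes the isopropyl-bearing carbon as R) followed by intramolecular aldol condensation (Robinson-type annulation) gives the enone.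

Step 2
Reactants: 5 1,3-dichloropropan-2-one
Product: 6 tert-butyl[(3-chloroprop-1-en-2-yl)oxy]dimethylsilane
Conditions: Zn dust, tBuMe2SiCl, THF/DMPU, 0 → 23 °C
Reagents that add atoms: tert-butyl(chloro)dimethylsilane (TBSCl), CC(C)(C)[Si](C)(C)Cl
Why: Reformatsky-type zinc insertion into one C–Cl bond gives a zinc enolate that is O-silylated to the 2-siloxyallyl chloride (reductive silylation of an α-halo ketone, by analogy with the known trimethylsilyl reagent).

Step 3
Reactants: 4 (R)-cryptone; 7 vinylmagnesium bromide; 6 tert-butyl[(3-chloroprop-1-en-2-yl)oxy]dimethylsilane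
Product: 9 (2S,3R,4R)-2-{2-[(tert-butyldimethylsilyl)oxy]prop-2-en-1-yl}-3-ethenyl-4-(propan-2-yl)cyclohexan-1-one, via magnesium enolate 8 (not isolated)
Conditions: 7, CuBr·SMe2 (10 mol %), THF, −78 °C; then 6, NaI (20 mol %), DMPU, −78 → 0 °C
Reagents that add atoms: none
Why: Copper-catalysed conjugate addition places the vinyl group anti to the isopropyl group (sets the future C3a) and the regiodefined enolate is alkylated anti to the new vinyl group (sets the future C7a), giving the all-equatorial trans,trans ketone (three-component conjugate addition–enolate alkylation).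

Step 4
Reactants: 9 (2S,3R,4R)-2-{2-[(tert-butyldimethylsilyl)oxy]prop-2-en-1-yl}-3-ethenyl-4-(propan-2-yl)cyclohexan-1-one
Product: 10 tert-butyl({3-[(1S,2R,3R)-2-ethenyl-6-methylidene-3-(propan-2-yl)cyclohexyl]prop-1-en-2-yl}oxy)dimethylsilane
Conditions: Ph3PCH3Br, KOtBu, THF, 0 → 65 °C
Reagents that add atoms: methyltriphenylphosphonium bromide, C[P+](c1ccccc1)(c1ccccc1)c1ccccc1.[Br-]
Why: Wittig methylenation of the only carbonyl group present; the silyl enol ether tolerates the ylide and the α-carbon is already the thermodynamic equatorial epimer.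

Step 5
Reactants: 10 tert-butyl({3-[(1S,2R,3R)-2-ethenyl-6-methylidene-3-(propan-2-yl)cyclohexyl]prop-1-en-2-yl}oxy)dimethylsilane
Product: 11 tert-butyldimethyl{[(3aR,4R,7aS)-7-methylidene-4-(propan-2-yl)-3a,4,5,6,7,7a-hexahydro-1H-inden-2-yl]oxy}silane
Conditions: second-generation Grubbs catalyst RuCl2(H2IMes)(PCy3)(=CHPh) (5 mol %), toluene, 70 °C
Reagents that add atoms: none
Why: Ring-closing metathesis of the vinyl group onto the 2-siloxyalkene (the exocyclic methylene cannot close a five-membered ring) forms the trans-fused five-membered ring as a regiodefined C2–C3 enol silane without touching a stereocentre.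

Step 6
Reactants: 11 tert-butyldimethyl{[(3aR,4R,7aS)-7-methylidene-4-(propan-2-yl)-3a,4,5,6,7,7a-hexahydro-1H-inden-2-yl]oxy}silane; 12 acetaldehyde
Product: 15 (3R,3aR,4R,7aS)-3-[(1S)-1-hydroxyethyl]-7-methylidene-4-(propan-2-yl)octahydro-2H-inden-2-one, via lithium enolate 13 (not isolated), via titanium enolate 14 (not isolated)
Conditions: MeLi, THF, 0 → 23 °C; ClTi(OiPr)3, −78 °C; 12, −78 °C; aq NH4Cl
Reagents that add atoms: none
Why: The regiodefined enolate adds acetaldehyde at C3 on the top face, anti to the C3a–C4 bond (trans-selective trapping of a β-substituted cyclopentanone enolate), and the triisopropoxytitanium enolate gives the syn aldol irrespective of enolate geometry (titanium-enolate aldol addition), which sets C1′ as S.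

Step 7
Reactants: 15 (3R,3aR,4R,7aS)-3-[(1S)-1-hydroxyethyl]-7-methylidene-4-(propan-2-yl)octahydro-2H-inden-2-one
Product: 16 (3R,3aR,4R,7aS)-3-[(1S)-1-(acetyloxy)ethyl]-7-methylidene-4-(propan-2-yl)octahydro-2H-inden-2-one
Conditions: Ac2O, pyridine, DMAP (5 mol %), CH2Cl2, 0 °C
Reagents that add atoms: acetic anhydride, CC(=O)OC(C)=O
Why: O-acylation with retention at C1′; cold, weakly basic conditions avoid β-elimination of the β-acetoxy ketone.

Step 8
Reactants: 16 (3R,3aR,4R,7aS)-3-[(1S)-1-(acetyloxy)ethyl]-7-methylidene-4-(propan-2-yl)octahydro-2H-inden-2-one; 17 (2R)-2-methylbutanoic acid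
Product: 19 (1R,3R,3aR,4R,7aS)-3-[(1S)-1-(acetyloxy)ethyl]-7-methylidene-2-oxo-4-(propan-2-yl)octahydro-1H-inden-1-yl (2R)-2-methylbutanoate, via enol silane 18 (not isolated)
Conditions: LiN(SiMe3)2, Me3SiCl, THF, −78 °C; then PhI[O2CCH(CH3)C2H5]2 (made from PhI(OAc)2 and 17 (2 equiv), PhCl, 50 °C, reduced pressure), Me3SiOTf (10 mol %), CH2Cl2, −78 → −20 °C
Reagents that add atoms: none
Why: Proposed new method: kinetic deprotonation at the C1 methylene gives enol silane 18, whose C1 attacks the silyl-triflate-activated trivalent-iodine bis-carboxylate from the open bottom face (anti to the C7a–C7 bond) to give a C1-bound phenyliodonio ketone, and the (2R)-2-methylbutanoate then displaces iodobenzene (a hypernucleofuge) by SN2 from the top face, so the C1–O bond forms with net inversion relative to electrophile approach and the ester ends up cis to H-3a (1R), the contra-steric epimer that direct electrophilic oxygenation would not give; the closest known reaction types are the Koser/Moriarty α-oxygenation of ketones and enol silanes with trivalent-iodine reagents and the Rubottom silver carboxylate–iodine acyloxylation of enol silanes, but transfer of a stoichiometric chiral aliphatic carboxylate with this stereoinvertive outcome next to a ring fusion has not been shown.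

Step 9
Reactants: 19 (1R,3R,3aR,4R,7aS)-3-[(1S)-1-(acetyloxy)ethyl]-7-methylidene-2-oxo-4-(propan-2-yl)octahydro-1H-inden-1-yl (2R)-2-methylbutanoate
Product: 20 (1R,3R,3aR,4R,6S,7aS)-3-[(1S)-1-(acetyloxy)ethyl]-6-hydroxy-7-methylidene-2-oxo-4-(propan-2-yl)octahydro-1H-inden-1-yl (2R)-2-methylbutanoate
Conditions: SeO2 (0.3 equiv), tBuOOH (3 equiv), CH2Cl2, 0 → 23 °C
Reagents that add atoms: tert-butyl hydroperoxide, CC(C)(C)OO
Why: Selenium dioxide allylic oxidation (ene reaction at the methylene terminus with loss of the axial C6–H, then [2,3]-sigmatropic shift) returns the double bond to the exocyclic position and delivers oxygen axially on the bottom face (6S), the ring CH2 reacting in preference to the tertiary C7a–H.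

Step 10
Reactants: 20 (1R,3R,3aR,4R,6S,7aS)-3-[(1S)-1-(acetyloxy)ethyl]-6-hydroxy-7-methylidene-2-oxo-4-(propan-2-yl)octahydro-1H-inden-1-yl (2R)-2-methylbutanoate; 21 (2E)-3-methylpent-2-enoic acid
Product: 22 (1R,3R,3aR,4R,6S,7aS)-3-[(1S)-1-(acetyloxy)ethyl]-7-methylidene-1-{[(2R)-2-methylbutanoyl]oxy}-2-oxo-4-(propan-2-yl)octahydro-1H-inden-6-yl (2E)-3-methylpent-2-enoate (CNP0289166.2)
Conditions: DCC, DMAP (10 mol %), CH2Cl2, 0 → 23 °C
Reagents that add atoms: none
Why: Steglich esterification acylates the axial allylic alcohol with retention at C6 and leaves the E double bond of the acid untouched; DMAP is kept catalytic and cold to spare the base-sensitive C1 centre and the β-acetoxy ketone.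

**Compound list**

1 | 3-methylbutanal (isovaleraldehyde) | CC(C)CC=O | starting material
2 | but-3-en-2-one (methyl vinyl ketone) | CC(=O)C=C | starting material
3 | (2R)-5-oxo-2-(propan-2-yl)hexanal | O=C[C@@H](C(C)C)CCC(C)=O | intermediate
4 | (4R)-4-(propan-2-yl)cyclohex-2-en-1-one [(R)-cryptone] | O=C1C=C[C@@H](C(C)C)CC1 | intermediate
5 | 1,3-dichloropropan-2-one | ClCC(=O)CCl | starting material
6 | tert-butyl[(3-chloroprop-1-en-2-yl)oxy]dimethylsilane | C=C(CCl)O[Si](C)(C)C(C)(C)C | intermediate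
7 | vinylmagnesium bromide | C=C[Mg]Br | starting material
8 | bromomagnesium (3R,4R)-3-ethenyl-4-(propan-2-yl)cyclohex-1-en-1-olate | Br[Mg]OC1=C[C@H](C=C)[C@@H](C(C)C)CC1 | intermediate
9 | (2S,3R,4R)-2-{2-[(tert-butyldimethylsilyl)oxy]prop-2-en-1-yl}-3-ethenyl-4-(propan-2-yl)cyclohexan-1-one | O=C1[C@@H](CC(=C)O[Si](C)(C)C(C)(C)C)[C@H](C=C)[C@@H](C(C)C)CC1 | intermediate
10 | tert-butyl({3-[(1S,2R,3R)-2-ethenyl-6-methylidene-3-(propan-2-yl)cyclohexyl]prop-1-en-2-yl}oxy)dimethylsilane | C=C1[C@@H](CC(=C)O[Si](C)(C)C(C)(C)C)[C@H](C=C)[C@@H](C(C)C)CC1 | intermediate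
11 | tert-butyldimethyl{[(3aR,4R,7aS)-7-methylidene-4-(propan-2-yl)-3a,4,5,6,7,7a-hexahydro-1H-inden-2-yl]oxy}silane (trans-fused) | C=C1[C@@H]2[C@H](C=C(O[Si](C)(C)C(C)(C)C)C2)[C@@H](C(C)C)CC1 | intermediate
12 | acetaldehyde | CC=O | starting material
13 | lithium (3aR,4R,7aS)-7-methylidene-4-(propan-2-yl)-3a,4,5,6,7,7a-hexahydro-1H-inden-2-olate | C=C1[C@@H]2[C@H](C=C(O[Li])C2)[C@@H](C(C)C)CC1 | intermediate
14 | tri(propan-2-yloxy)titanium (3aR,4R,7aS)-7-methylidene-4-(propan-2-yl)-3a,4,5,6,7,7a-hexahydro-1H-inden-2-olate | C=C1[C@@H]2[C@H](C=C(O[Ti](OC(C)C)(OC(C)C)OC(C)C)C2)[C@@H](C(C)C)CC1 | intermediate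
15 | (3R,3aR,4R,7aS)-3-[(1S)-1-hydroxyethyl]-7-methylidene-4-(propan-2-yl)octahydro-2H-inden-2-one | C=C1[C@@H]2[C@H]([C@H]([C@H](C)O)C(=O)C2)[C@@H](C(C)C)CC1 | intermediate
16 | (3R,3aR,4R,7aS)-3-[(1S)-1-(acetyloxy)ethyl]-7-methylidene-4-(propan-2-yl)octahydro-2H-inden-2-one | C=C1[C@@H]2[C@H]([C@H]([C@H](C)OC(C)=O)C(=O)C2)[C@@H](C(C)C)CC1 | intermediate
17 | (2R)-2-methylbutanoic acid | OC(=O)[C@H](C)CC | starting material
18 | (1S)-1-{(3R,3aR,4R,7aR)-7-methylidene-4-(propan-2-yl)-2-[(trimethylsilyl)oxy]-3a,4,5,6,7,7a-hexahydro-3H-inden-3-yl}ethyl acetate (C1=C2 enol silane of 16) | C=C1[C@@H]2[C@H]([C@H]([C@H](C)OC(C)=O)C(O[Si](C)(C)C)=C2)[C@@H](C(C)C)CC1 | intermediate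
19 | (1R,3R,3aR,4R,7aS)-3-[(1S)-1-(acetyloxy)ethyl]-7-methylidene-2-oxo-4-(propan-2-yl)octahydro-1H-inden-1-yl (2R)-2-methylbutanoate | C=C1[C@@H]2[C@H]([C@H]([C@H](C)OC(C)=O)C(=O)[C@@H]2OC(=O)[C@H](C)CC)[C@@H](C(C)C)CC1 | intermediate
20 | (1R,3R,3aR,4R,6S,7aS)-3-[(1S)-1-(acetyloxy)ethyl]-6-hydroxy-7-methylidene-2-oxo-4-(propan-2-yl)octahydro-1H-inden-1-yl (2R)-2-methylbutanoate | C=C1[C@@H]2[C@H]([C@H]([C@H](C)OC(C)=O)C(=O)[C@@H]2OC(=O)[C@H](C)CC)[C@@H](C(C)C)C[C@@H]1O | intermediate
21 | (2E)-3-methylpent-2-enoic acid | OC(=O)/C=C(\C)CC | starting material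
22 | (1R,3R,3aR,4R,6S,7aS)-3-[(1S)-1-(acetyloxy)ethyl]-7-methylidene-1-{[(2R)-2-methylbutanoyl]oxy}-2-oxo-4-(propan-2-yl)octahydro-1H-inden-6-yl (2E)-3-methylpent-2-enoate | C=C1[C@@H]2[C@H]([C@H]([C@H](C)OC(C)=O)C(=O)[C@@H]2OC(=O)[C@H](C)CC)[C@@H](C(C)C)C[C@@H]1OC(=O)/C=C(\C)CC | target

**Step count**
- Total steps: 10 (steps 1–10; step 2 is a one-step reagent preparation).
- Longest linear sequence: 9 steps (1, 3–10) from isovaleraldehyde.

**Three steps most likely to fail, with fallbacks**

Step 8, the new acyloxylation. The risks are retentive ligand coupling or reaction through an O-bound iodane (either would give the C1 epimer), oxidative dimerisation of 18, and attack of the iodane on the methylidene group. The known-chemistry fallback sets out from 16. Its kinetic lithium enolate (LiN(SiMe3)2, THF, −78 °C) is hydroxylated with 2-(phenylsulfonyl)-3-phenyloxaziridine (Davis oxidation) on the open bottom face, giving (1S,3R,3aR,4R,7aS)-3-[(1S)-1-(acetyloxy)ethyl]-1-hydroxy-7-methylidene-4-(propan-2-yl)octahydro-2H-inden-2-one F1. Mitsunobu esterification of F1 with 17 (PPh3, DIAD, toluene, 0 °C) inverts C1 and comes back to the route at 19.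

Step 6, the aldol. The risks are the syn/anti ratio with a small aldehyde and the facial control at C3. The fallback sets out from 11 through lithium enolate 13, which is transmetallated with chlorodicyclohexylborane to dicyclohexylboryl (3aR,4R,7aS)-7-methylidene-4-(propan-2-yl)-3a,4,5,6,7,7a-hexahydro-1H-inden-2-yl ether (boron enolate) F2. Its closed chair transition state adds acetaldehyde to give the anti aldol (3R,3aR,4R,7aS)-3-[(1R)-1-hydroxyethyl]-7-methylidene-4-(propan-2-yl)octahydro-2H-inden-2-one F3. A Mitsunobu reaction of F3 with acetic acid (PPh3, DIAD, THF, 0 °C) forms the acetate with inversion at C1′ and comes back to the route at 16, bypassing 15 and step 7.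

Step 3, the one-pot alkylation of a magnesium enolate with the sensitive, non-commercial chloride 6 (this also covers a poor step 2). The fallback sets out from 4. Enolate 8 is trapped with propargyl bromide to give (2S,3R,4R)-3-ethenyl-4-(propan-2-yl)-2-(prop-2-yn-1-yl)cyclohexan-1-one F4. Wittig methylenation (Ph3PCH3Br, KOtBu) gives 3-[(1S,2R,3R)-2-ethenyl-6-methylidene-3-(propan-2-yl)cyclohexyl]prop-1-yne F5. Markovnikov hydration of the alkyne catalysed by (Ph3P)AuNTf2 (MeOH/H2O) gives 1-[(1S,2R,3R)-2-ethenyl-6-methylidene-3-(propan-2-yl)cyclohexyl]propan-2-one F6. Kinetic deprotonation on the methyl side (LiN(iPr)2, THF, −78 °C) and O-silylation with tBuMe2SiCl/DMPU comes back to the route at 10.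

Further compounds
F1 | step 8 | (1S,3R,3aR,4R,7aS)-3-[(1S)-1-(acetyloxy)ethyl]-1-hydroxy-7-methylidene-4-(propan-2-yl)octahydro-2H-inden-2-one | C=C1[C@@H]2[C@H]([C@H]([C@H](C)OC(C)=O)C(=O)[C@H]2O)[C@@H](C(C)C)CC1
F2 | step 6 | dicyclohexylboryl (3aR,4R,7aS)-7-methylidene-4-(propan-2-yl)-3a,4,5,6,7,7a-hexahydro-1H-inden-2-yl ether (boron enolate) | C=C1[C@@H]2[C@H](C=C(OB(C3CCCCC3)C3CCCCC3)C2)[C@@H](C(C)C)CC1
F3 | step 6 | (3R,3aR,4R,7aS)-3-[(1R)-1-hydroxyethyl]-7-methylidene-4-(propan-2-yl)octahydro-2H-inden-2-one | C=C1[C@@H]2[C@H]([C@H]([C@@H](C)O)C(=O)C2)[C@@H](C(C)C)CC1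
F4 | step 3 | (2S,3R,4R)-3-ethenyl-4-(propan-2-yl)-2-(prop-2-yn-1-yl)cyclohexan-1-one | O=C1[C@@H](CC#C)[C@H](C=C)[C@@H](C(C)C)CC1
F5 | step 3 | 3-[(1S,2R,3R)-2-ethenyl-6-methylidene-3-(propan-2-yl)cyclohexyl]prop-1-yne | C=C1[C@@H](CC#C)[C@H](C=C)[C@@H](C(C)C)CC1
F6 | step 3 | 1-[(1S,2R,3R)-2-ethenyl-6-methylidene-3-(propan-2-yl)cyclohexyl]propan-2-one | C=C1[C@@H](CC(C)=O)[C@H](C=C)[C@@H](C(C)C)CC1
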